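**Strategy.** The tetrahydrofuran is opened at O1–C2 and its chain C5–C4–C3–CH2OH (ring carbons C5, C4 and C3 plus the exocyclic hydroxymethyl carbon) is read as a masked butenolide: C5 as the lactone carbonyl, the hydroxymethyl carbon as a chiral menthyl acetal. In one pot, lithiated 2-(3,4,5-trimethoxyphenyl)-1,3-dithiane adds to this furanone and the resulting enolate is benzylated with O-benzylvanillyl bromide, which creates the ArCH2–C4 bond and both stereocentres C3 and C4 (trans on the lactone, hence cis on the later tetrahydrofuran). Dithiane hydrolysis, global hydride reduction and acid-mediated cycloetherification (C2 set trans to C3) then give the ring, and debenzylation the target.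

Key step: step 3

Remark on the chemistry: the (+)-menthol-derived (5S)-menthyloxyfuranone is assumed to be purchasable, like its well-known enantiomer. Tetrahydrofuran numbering throughout: O1, C2 (aryl), C3 (CH2OH), C4 (benzyl), C5. The target is (2R,3S,4S): 2,3-trans and 3,4-cis.

Step 1
Reactants: 1 3,4,5-trimethoxybenzaldehyde; 2 propane-1,3-dithiol
Product: 3 2-(3,4,5-trimethoxyphenyl)-1,3-dithiane
Conditions: BF3·OEt2 (cat.), CH2Cl2, 0 °C to rt
Reagents that add atoms: none
Why: Lewis-acid-catalysed dithioacetalisation of an aromatic aldehyde gives the acyl-anion equivalent (umpolung) that will deliver C2 and its aryl group.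

Step 2
Reactants: 4 [4-(benzyloxy)-3-methoxyphenyl]methanol
Product: 5 1-(benzyloxy)-4-(bromomethyl)-2-methoxybenzene
Conditions: PBr3, Et2O, 0 °C
Reagents that add atoms: phosphorus tribromide, BrP(Br)Br
Why: Substitution of an electron-rich benzylic alcohol by bromide with PBr3 should be clean at 0 °C; the bromide is used fresh.

Step 3
Reactants: 3 2-(3,4,5-trimethoxyphenyl)-1,3-dithiane; 6 (5S)-5-{[(1S,2R,5S)-5-methyl-2-(propan-2-yl)cyclohexyl]oxy}furan-2(5H)-one; 5 1-(benzyloxy)-4-(bromomethyl)-2-methoxybenzene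
Product: 9 (3S,4S,5S)-3-[4-(benzyloxy)-3-methoxybenzyl]-5-{[(1S,2R,5S)-5-methyl-2-(propan-2-yl)cyclohexyl]oxy}-4-[2-(3,4,5-trimethoxyphenyl)-1,3-dithian-2-yl]dihydrofuran-2(3H)-one, via lithiated dithiane 7 (not isolated), via lithium lactone enolate 8 (not isolated)
Conditions: n-BuLi, THF, −78 to −20 °C; then 6, −78 °C; then 5, DMPU, −78 °C to rt
Reagents that add atoms: none
Why: n-BuLi deprotonates 3 to the sulfur-stabilised benzylic anion 7, which adds in conjugate fashion to the furanone carbon β to the carbonyl (lactone C4, the later tetrahydrofuran C3) to give lithium enolate 8, and 8 then displaces bromide from 5 in an SN2 C-alkylation at lactone C3 (the later tetrahydrofuran C4), forming the ArCH2–C bond. The closest known reaction type is the tandem conjugate addition–enolate alkylation of γ-alkoxybutenolides (three-component coupling of a dithiane anion, a butenolide and a benzylic halide). No ring is closed in this step. The stereocentre at lactone C4 is controlled by the acetal carbon C5, whose menthyloxy group shields one face so that 7 enters anti to it; the stereocentre at lactone C3 is controlled by the bulky dithianyl group just installed at C4, the benzyl group entering anti to it, which should give the trans,trans lactone. The step needs 1,4- over 1,2-addition, secured by the soft, hindered, doubly sulfur-stabilised anion, and C-monoalkylation of the enolate, secured by the reactive benzylic bromide with DMPU and by the hindered tertiary α-carbon of the product, which should not enolise and react again.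

Step 4
Reactants: 9 the dithianyl lactone from step 3
Product: 10 (3S,4S,5S)-3-[4-(benzyloxy)-3-methoxybenzyl]-5-{[(1S,2R,5S)-5-methyl-2-(propan-2-yl)cyclohexyl]oxy}-4-(3,4,5-trimethoxybenzoyl)dihydrofuran-2(3H)-one
Conditions: HgO, BF3·OEt2, THF/H2O, rt
Reagents that add atoms: water, O
Why: Thiophilic hydrolysis of the dithioacetal (dethioacetalisation) should free the aryl ketone without touching the benzyl ether or lactone; the ketone α-centre should hold because the all-trans lactone is the thermodynamically preferred epimer, and any partial hydrolysis of the menthyl acetal is harmless because the lactol converges in step 5.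

Step 5
Reactants: 10 the keto lactone from step 4
Product: 11 (2S,3S)-2-[4-(benzyloxy)-3-methoxybenzyl]-3-[hydroxy(3,4,5-trimethoxyphenyl)methyl]butane-1,4-diol (both carbinol epimers)
Conditions: LiAlH4, THF, 0 °C to rt; aqueous work-up
Reagents that add atoms: none
Why: Hydride reduction of the ketone and of the γ-alkoxybutyrolactone pseudo-ester (lactone carbonyl, then the aldehyde released from the hemiacetal) should give the triol and free the menthol auxiliary in one operation; the carbinol epimer mixture is of no consequence because step 6 passes through the benzylic cation.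

Step 6
Reactants: 11 the triol from step 5
Product: 12 [(2R,3S,4S)-4-[4-(benzyloxy)-3-methoxybenzyl]-2-(3,4,5-trimethoxyphenyl)tetrahydrofuran-3-yl]methanol
Conditions: camphor-10-sulfonic acid (cat.), CH2Cl2, 0 °C to rt
Reagents that add atoms: none
Why: Acid-catalysed SN1 cycloetherification: the 3,4,5-trimethoxybenzylic alcohol ionises and the cation is captured by the C5 hydroxyl to close the five-membered ring (the other primary hydroxyl could only give an oxetane), and C2 should be set trans to the C3 hydroxymethyl group because the aryl group avoids the C3 substituent in the transition state and in the more stable product.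

Step 7
Reactants: 12 the benzyl-protected tetrahydrofuran from step 6
Product: 13 [(2R,3S,4S)-4-(4-hydroxy-3-methoxybenzyl)-2-(3,4,5-trimethoxyphenyl)tetrahydrofuran-3-yl]methanol (target)
Conditions: H2 (1 atm), 10% Pd/C, EtOAc/MeOH, rt
Reagents that add atoms: none
Why: Hydrogenolysis of the aryl benzyl ether over Pd/C should be much faster than cleavage of the benzylic C2–O1 bond of the non-phenolic 2-aryltetrahydrofuran under neutral conditions at 1 atm, and no stereocentre is touched.

**Compound list**

1 | 3,4,5-trimethoxybenzaldehyde | COc1cc(C=O)cc(OC)c1OC | starting material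
2 | propane-1,3-dithiol | SCCCS | starting material
3 | 2-(3,4,5-trimethoxyphenyl)-1,3-dithiane | COc1cc(C2SCCCS2)cc(OC)c1OC | intermediate
4 | [4-(benzyloxy)-3-methoxyphenyl]methanol | COc1cc(CO)ccc1OCc1ccccc1 | starting material
5 | 1-(benzyloxy)-4-(bromomethyl)-2-methoxybenzene | COc1cc(CBr)ccc1OCc1ccccc1 | intermediate
6 | (5S)-5-{[(1S,2R,5S)-5-methyl-2-(propan-2-yl)cyclohexyl]oxy}furan-2(5H)-one | O=C1O[C@H](O[C@H]2C[C@@H](C)CC[C@@H]2C(C)C)C=C1 | starting material
7 | 2-lithio-2-(3,4,5-trimethoxyphenyl)-1,3-dithiane | [Li]C1(c2cc(OC)c(OC)c(OC)c2)SCCCS1 | intermediate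
8 | lithium (4S,5S)-5-{[(1S,2R,5S)-5-methyl-2-(propan-2-yl)cyclohexyl]oxy}-4-[2-(3,4,5-trimethoxyphenyl)-1,3-dithian-2-yl]-4,5-dihydrofuran-2-olate | [Li]OC1=C[C@H](C2(c3cc(OC)c(OC)c(OC)c3)SCCCS2)[C@@H](O[C@H]4C[C@@H](C)CC[C@@H]4C(C)C)O1 | intermediate
9 | (3S,4S,5S)-3-[4-(benzyloxy)-3-methoxybenzyl]-5-{[(1S,2R,5S)-5-methyl-2-(propan-2-yl)cyclohexyl]oxy}-4-[2-(3,4,5-trimethoxyphenyl)-1,3-dithian-2-yl]dihydrofuran-2(3H)-one | O=C1O[C@H](O[C@H]2C[C@@H](C)CC[C@@H]2C(C)C)[C@@H](C3(c4cc(OC)c(OC)c(OC)c4)SCCCS3)[C@@H]1Cc1ccc(OCc5ccccc5)c(OC)c1 | intermediate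
10 | (3S,4S,5S)-3-[4-(benzyloxy)-3-methoxybenzyl]-5-{[(1S,2R,5S)-5-methyl-2-(propan-2-yl)cyclohexyl]oxy}-4-(3,4,5-trimethoxybenzoyl)dihydrofuran-2(3H)-one | O=C1O[C@H](O[C@H]2C[C@@H](C)CC[C@@H]2C(C)C)[C@@H](C(=O)c3cc(OC)c(OC)c(OC)c3)[C@@H]1Cc1ccc(OCc4ccccc4)c(OC)c1 | intermediate
11 | (2S,3S)-2-[4-(benzyloxy)-3-methoxybenzyl]-3-[hydroxy(3,4,5-trimethoxyphenyl)methyl]butane-1,4-diol (both carbinol epimers) | COc1cc(C[C@H](CO)[C@@H](CO)C(O)c2cc(OC)c(OC)c(OC)c2)ccc1OCc1ccccc1 | intermediate
12 | [(2R,3S,4S)-4-[4-(benzyloxy)-3-methoxybenzyl]-2-(3,4,5-trimethoxyphenyl)tetrahydrofuran-3-yl]methanol | COc1cc(C[C@@H]2CO[C@@H](c3cc(OC)c(OC)c(OC)c3)[C@@H]2CO)ccc1OCc1ccccc1 | intermediate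
13 | [(2R,3S,4S)-4-(4-hydroxy-3-methoxybenzyl)-2-(3,4,5-trimethoxyphenyl)tetrahydrofuran-3-yl]methanol | COc1cc(C[C@@H]2CO[C@@H](c3cc(OC)c(OC)c(OC)c3)[C@@H]2CO)ccc1O | target

**Step count.** Total: 7 steps. Longest linear sequence: 6 steps (1 → 3 → 9 → 10 → 11 → 12 → 13).

**Steps most likely to fail**

Step 3. The C-benzylation of the hindered enolate may be sluggish next to the quaternary dithianyl carbon, so that proton transfer returns the unalkylated Michael adduct. The fallback replaces alkylation by aldol addition and deoxygenation. It sets out from enolate 8 (made from 3 and 6 as before), which is trapped at −78 °C with the far more electrophilic 4-(benzyloxy)-3-methoxybenzaldehyde. This should give the aldol adduct (3R,4S,5S)-3-{[4-(benzyloxy)-3-methoxyphenyl](hydroxy)methyl}-5-(menthyloxy)-4-[2-(3,4,5-trimethoxyphenyl)-1,3-dithian-2-yl]dihydrofuran-2(3H)-one F1, as carbinol epimers, with the same C–C bond in place trans to the dithianyl group. Acylation with phenyl chlorothionoformate (pyridine, DMAP, CH2Cl2) gives the O-phenyl thionocarbonate F2. Barton–McCombie deoxygenation (Bu3SnH, AIBN, toluene, 80 °C) then removes the benzylic oxygen without a cationic intermediate and comes back to the route at 9.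

Step 6. The benzylic cation may be captured by the vanillyl ring para to its methoxy group (a six-membered Friedel–Crafts closure to an aryltetralin) in competition with ether formation. The fallback blocks that position with a removable bromine. It sets out from ketone 10, in which the trimethoxyphenyl ring is deactivated by the carbonyl group. NBS (MeCN, 0 °C, dark) should therefore brominate only the vanillyl ring, giving (3S,4S,5S)-3-[4-(benzyloxy)-2-bromo-5-methoxybenzyl]-5-(menthyloxy)-4-(3,4,5-trimethoxybenzoyl)dihydrofuran-2(3H)-one F3. LiAlH4 as in step 5 gives the bromo triol (2S,3S)-2-[4-(benzyloxy)-2-bromo-5-methoxybenzyl]-3-[hydroxy(3,4,5-trimethoxyphenyl)methyl]butane-1,4-diol F4. Camphor-10-sulfonic acid closes it to the bromo tetrahydrofuran [(2R,3S,4S)-4-[4-(benzyloxy)-2-bromo-5-methoxybenzyl]-2-(3,4,5-trimethoxyphenyl)tetrahydrofuran-3-yl]methanol F5. H2, Pd/C, Et3N in MeOH removes bromine and benzyl together and comes back to the route at 13.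

Step 7. Over-reduction may open the benzylic C2–O1 bond of the tetrahydrofuran while the benzyl ether is being removed. The fallback reverses the order of deprotection and ring closure, so that no benzylic ring ether meets the catalyst. It sets out from triol 11: H2, Pd/C, EtOAc removes the benzyl group at the open-chain stage to give the phenolic triol (2S,3S)-2-(4-hydroxy-3-methoxybenzyl)-3-[hydroxy(3,4,5-trimethoxyphenyl)methyl]butane-1,4-diol F6. Camphor-10-sulfonic acid in CH2Cl2/THF then closes the ring as in step 6 and comes back to the route at 13.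

**Further compounds**

F1 | step 3 | (3R,4S,5S)-3-{[4-(benzyloxy)-3-methoxyphenyl](hydroxy)methyl}-5-{[(1S,2R,5S)-5-methyl-2-(propan-2-yl)cyclohexyl]oxy}-4-[2-(3,4,5-trimethoxyphenyl)-1,3-dithian-2-yl]dihydrofuran-2(3H)-one (carbinol epimers) | O=C1O[C@H](O[C@H]2C[C@@H](C)CC[C@@H]2C(C)C)[C@@H](C3(c4cc(OC)c(OC)c(OC)c4)SCCCS3)[C@@H]1C(O)c1ccc(OCc5ccccc5)c(OC)c1
F2 | step 3 | O-phenyl thionocarbonate of F1 at the benzylic hydroxyl | O=C1O[C@H](O[C@H]2C[C@@H](C)CC[C@@H]2C(C)C)[C@@H](C3(c4cc(OC)c(OC)c(OC)c4)SCCCS3)[C@@H]1C(OC(=S)Oc6ccccc6)c1ccc(OCc5ccccc5)c(OC)c1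
F3 | step 6 | (3S,4S,5S)-3-[4-(benzyloxy)-2-bromo-5-methoxybenzyl]-5-{[(1S,2R,5S)-5-methyl-2-(propan-2-yl)cyclohexyl]oxy}-4-(3,4,5-trimethoxybenzoyl)dihydrofuran-2(3H)-one | O=C1O[C@H](O[C@H]2C[C@@H](C)CC[C@@H]2C(C)C)[C@@H](C(=O)c3cc(OC)c(OC)c(OC)c3)[C@@H]1Cc1cc(OC)c(OCc4ccccc4)cc1Br
F4 | step 6 | (2S,3S)-2-[4-(benzyloxy)-2-bromo-5-methoxybenzyl]-3-[hydroxy(3,4,5-trimethoxyphenyl)methyl]butane-1,4-diol (both carbinol epimers) | COc1cc(C[C@H](CO)[C@@H](CO)C(O)c2cc(OC)c(OC)c(OC)c2)c(Br)cc1OCc1ccccc1
F5 | step 6 | [(2R,3S,4S)-4-[4-(benzyloxy)-2-bromo-5-methoxybenzyl]-2-(3,4,5-trimethoxyphenyl)tetrahydrofuran-3-yl]methanol | COc1cc(C[C@@H]2CO[C@@H](c3cc(OC)c(OC)c(OC)c3)[C@@H]2CO)c(Br)cc1OCc1ccccc1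
F6 | step 7 | (2S,3S)-2-(4-hydroxy-3-methoxybenzyl)-3-[hydroxy(3,4,5-trimethoxyphenyl)methyl]butane-1,4-diol (both carbinol epimers) | COc1cc(C[C@H](CO)[C@@H](CO)C(O)c2cc(OC)c(OC)c(OC)c2)ccc1O
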